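**Retrosynthetic overview**

1. The plan rests on the O1–C2 bond and the aromatic pyranone ring C. Both are made in one oxidation from a 2-hydroxyaryl ketone whose C2=C3 double bond already lies inside the seven-membered ring D (C2–C3–C1''–C2''–O–C2'–C1').
2. Target ⇒ Suzuki–Miyaura coupling at C6 ⇒ 6-bromo diphenol ⇒ BCl3 ether cleavage ⇒ O-benzyl/O-methyl bromochromone ⇒ iodide-mediated anodic closure of ring C ⇒ ring D enone.
3. Ring D enone ⇒ FeCl3 alkyne–carbonyl metathesis (forms C2=C3 and C4=O) ⇒ SNAr aryl ether (O–C2') ⇒ Sonogashira coupling of a ring A iodide with a six-carbon alkynol ⇒ acetylide opening of a glycerate-derived epoxide that carries C2''.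
4. Ring order: rings A and B are bought, ring D closes in step 10, ring C in step 12. C2'' (S) comes from methyl (S)-glycerate acetonide and its C–O bond is never broken.

Key step: step 12

Remark: flavone numbering is used for the tetracycles (O1 and C2–C8a for rings C and A, C1'–C6' for ring B, ring D = C2–C3–C1''H2–C2''H–O–C2'–C1' with C(CH3)2OH on C2''); "oxepinoflavone" stands for this ring system, and the (E)-alkenyl pinacol boronate and LiC≡CH·H2NCH2CH2NH2 are assumed to be purchasable.

**Route**

Step 1
Reactants: 1 methyl (S)-2,2-dimethyl-1,3-dioxolane-4-carboxylate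
Product: 2 (S)-2-(2,2-dimethyl-1,3-dioxolan-4-yl)propan-2-ol
Conditions: MeMgBr (3 equiv), THF, 0 °C to rt; then aq. NH4Cl
Reagents that add atoms: methylmagnesium bromide, C[Mg]Br
Why: Double Grignard addition to the ester should give the tertiary carbinol, and at 0 °C addition outruns enolisation of the alkoxy-substituted α-carbon, so the S centre of the pool (the later C2'') is carried over unchanged.

Step 2
Reactants: 2 (S)-2-(2,2-dimethyl-1,3-dioxolan-4-yl)propan-2-ol
Product: 3 (S)-4-[2-(methoxymethoxy)propan-2-yl]-2,2-dimethyl-1,3-dioxolane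
Conditions: NaH, MOMCl, Bu4NI (cat.), THF, 0 °C to rt
Reagents that add atoms: chloromethyl methyl ether, COCCl
Why: Williamson-type O-alkylation of the tertiary alkoxide with the activated chloromethyl ether masks the hydroxyl that could otherwise undergo Payne rearrangement in step 5, compete in the arylation of step 9 or trap the activated aldehyde in step 10.

Step 3
Reactants: 3 (S)-4-[2-(methoxymethoxy)propan-2-yl]-2,2-dimethyl-1,3-dioxolane
Product: 4 (S)-3-(methoxymethoxy)-3-methylbutane-1,2-diol
Conditions: AcOH/H2O (4:1), 40 °C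
Reagents that add atoms: none
Why: Acetal hydrolysis in aqueous acetic acid should cleave the terminal isopropylidene ketal much faster than the acyclic formaldehyde acetal, so the MOM ether is kept.

Step 4
Reactants: 4 (S)-3-(methoxymethoxy)-3-methylbutane-1,2-diol
Product: 6 (S)-2-[2-(methoxymethoxy)propan-2-yl]oxirane, via primary tosylate 5 (not isolated)
Conditions: NaH (2.2 equiv), 1-(p-toluenesulfonyl)imidazole (1.05 equiv), THF, 0 °C to rt
Reagents that add atoms: none
Why: The unhindered primary alkoxide should be sulfonylated selectively and the neighbouring secondary alkoxide then closes by intramolecular Williamson displacement (3-exo-tet), which leaves the C–O bond of the stereocentre intact and so retains S.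

Step 5
Reactants: 6 (S)-2-[2-(methoxymethoxy)propan-2-yl]oxirane and 7 lithium acetylide–ethylenediamine complex (LiC≡CH·H2NCH2CH2NH2)
Product: 8 (S)-2-(methoxymethoxy)-2-methylhex-5-yn-3-ol
Conditions: DMSO, 0 °C to rt; then H2O
Reagents that add atoms: none
Why: SN2 alkynylation of a terminal epoxide should take place only at the CH2 carbon, so the carbinol stereocentre is not touched and the C1''–C2'' unit with a free secondary hydroxyl is obtained.

Step 6
Reactants: 9 4-bromo-3,5-dimethoxyphenol
Product: 10 4-bromo-2-iodo-3,5-dimethoxyphenol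
Conditions: NIS (1.0 equiv), MeCN, 0 °C, dark
Reagents that add atoms: N-iodosuccinimide, O=C1CCC(=O)N1I
Why: Electrophilic aromatic iodination should give one mono-iodide because the two free ring positions are equivalent and both ortho to the hydroxyl.

Step 7
Reactants: 10 4-bromo-2-iodo-3,5-dimethoxyphenol
Product: 11 2-bromo-4-iodo-1,3-dimethoxy-5-(methoxymethoxy)benzene
Conditions: MOMCl, i-Pr2NEt, CH2Cl2, 0 °C to rt
Reagents that add atoms: chloromethyl methyl ether, COCCl
Why: O-Alkylation of the phenol (MOM protection) keeps the later ortho-alkynyl phenol from closing to a benzofuran and tolerates the base of steps 8 and 9.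

Step 8
Reactants: 11 2-bromo-4-iodo-1,3-dimethoxy-5-(methoxymethoxy)benzene and 8 (S)-2-(methoxymethoxy)-2-methylhex-5-yn-3-ol
Product: 12 (S)-6-[3-bromo-2,4-dimethoxy-6-(methoxymethoxy)phenyl]-2-(methoxymethoxy)-2-methylhex-5-yn-3-ol
Conditions: Pd(PPh3)2Cl2 (5 mol%), CuI (10 mol%), Et3N/THF, 60 °C, degassed
Reagents that add atoms: none
Why: Sonogashira coupling should be chemoselective because zerovalent palladium inserts into the C–I bond far faster than into the equally hindered, electron-rich C–Br bond, and the free secondary alcohol is tolerated.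

Step 9
Reactants: 12 (S)-6-[3-bromo-2,4-dimethoxy-6-(methoxymethoxy)phenyl]-2-(methoxymethoxy)-2-methylhex-5-yn-3-ol and 13 4-(benzyloxy)-2-fluorobenzaldehyde
Product: 14 (S)-4-(benzyloxy)-2-({6-[3-bromo-2,4-dimethoxy-6-(methoxymethoxy)phenyl]-2-(methoxymethoxy)-2-methylhex-5-yn-3-yl}oxy)benzaldehyde
Conditions: NaH (1.2 equiv), DMF, 0 °C; then 13, rt to 40 °C
Reagents that add atoms: none
Why: Nucleophilic aromatic substitution of the fluoride ortho to the formyl group by the sodium alkoxide forms the O–C2' bond at oxygen, so the configuration of the carbinol carbon is retained.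

Step 10
Reactants: 14 (S)-4-(benzyloxy)-2-({6-[3-bromo-2,4-dimethoxy-6-(methoxymethoxy)phenyl]-2-(methoxymethoxy)-2-methylhex-5-yn-3-yl}oxy)benzaldehyde
Product: 16 (S)-[8-(benzyloxy)-2-[2-(methoxymethoxy)propan-2-yl]-2,3-dihydro-1-benzoxepin-4-yl][3-bromo-2,4-dimethoxy-6-(methoxymethoxy)phenyl]methanone, via oxetene 15 (not isolated)
Conditions: FeCl3 (15 mol%), MeCN, rt to 50 °C
Reagents that add atoms: none
Why: In this known FeCl3-catalysed intramolecular alkyne–carbonyl metathesis of 2-(4-arylbut-3-ynyloxy)benzaldehydes, the CH2-bearing alkyne carbon should attack the activated aldehyde (seven-membered closure of ring D) because the vinyl cation character then lies next to the trioxygenated ring A, and the [2+2] oxetene opens electrocyclically to the conjugated aryl ketone without touching the stereocentre.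

Step 11
Reactants: 16 (S)-[8-(benzyloxy)-2-[2-(methoxymethoxy)propan-2-yl]-2,3-dihydro-1-benzoxepin-4-yl][3-bromo-2,4-dimethoxy-6-(methoxymethoxy)phenyl]methanone
Product: 17 (S)-[8-(benzyloxy)-2-(2-hydroxypropan-2-yl)-2,3-dihydro-1-benzoxepin-4-yl](3-bromo-6-hydroxy-2,4-dimethoxyphenyl)methanone
Conditions: HCl (3 M aq.), MeOH/THF, 45 °C
Reagents that add atoms: none
Why: Acid-catalysed acetal solvolysis in methanol should remove the aryl and the tertiary alkyl MOM group together, while the benzyl and methyl ethers, the aryl bromide and the enone are inert to dilute HCl.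

Step 12
Reactants: 17 (S)-[8-(benzyloxy)-2-(2-hydroxypropan-2-yl)-2,3-dihydro-1-benzoxepin-4-yl](3-bromo-6-hydroxy-2,4-dimethoxyphenyl)methanone
Product: 20 (2''S)-4'-benzyloxy-6-bromo-5,7-dimethoxy oxepinoflavone, via chromanone 18 (not isolated), via 3-iodochromanone 19 (not isolated)
Conditions: NH4I (0.5 equiv), DMSO, undivided cell, graphite anode, Pt cathode, constant current (10 mA, about 2.5 F per mol), 80 °C
Reagents that add atoms: none
Why: Iodide is oxidised at the anode to iodine, which is therefore present only at a low steady concentration, while protons delivered by NH4+ are reduced to H2 at the Pt cathode and the NH3 left behind serves as base. The ring A phenol adds to the enone β-carbon C2 in a reversible 6-endo-trig oxa-Michael closure that forms O1–C2 and ring C as chromanone 18; iodine then iodinates the C3 enol to give 19, and loss of HI across C2–C3 makes the pyranone aromatic. The closest known reaction is the iodine-mediated oxidative cyclisation of 2'-hydroxychalcones, α-substituted ones included, to flavones; only the way iodine is regenerated from iodide differs here. The product gains no stereocentre, because the transient C2 and C3 centres of 18 and 19 become sp2, and C2'' carries no acidic hydrogen and no leaving group in a β-position to an enolisable carbon, so it should stay S. The step needs closure at C2 only and oxidation without iodination of the activated rings A and B: the C2=C3 bond is locked inside ring D with C1'' on C3, so the phenol can only close the six-membered ring, and the small amount of electrogenerated iodine, any excess of which is reduced again at the cathode, disfavours aryl iodination.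

Step 13
Reactants: 20 (2''S)-4'-benzyloxy-6-bromo-5,7-dimethoxy oxepinoflavone
Product: 21 (2''S)-6-bromo-5,4'-dihydroxy-7-methoxy oxepinoflavone
Conditions: BCl3 (1 M in CH2Cl2, 6 equiv), C6HMe5 (3 equiv), CH2Cl2, −78 to 0 °C; then MeOH, aq. NaHCO3
Reagents that add atoms: none
Why: Lewis acid ether cleavage with BCl3 chelated between C4=O and the 5-oxygen should remove the peri methyl group but not the 7-methyl group, and it cleaves the benzyl ether with pentamethylbenzene as cation trap; the step is placed before the acid-sensitive styrenyl alkene is introduced.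

Step 14
Reactants: 21 (2''S)-6-bromo-5,4'-dihydroxy-7-methoxy oxepinoflavone and 22 (E)-4,4,5,5-tetramethyl-2-(3-methylbut-1-en-1-yl)-1,3,2-dioxaborolane
Product: 23 (2''S)-5,4'-dihydroxy-7-methoxy-6-[(E)-3-methylbut-1-en-1-yl] oxepinoflavone (target CNP0216454.2)
Conditions: Pd(OAc)2 (5 mol%), SPhos (10 mol%), K3PO4 (4 equiv), 1,4-dioxane/H2O (4:1), 90 °C, degassed
Reagents that add atoms: none
Why: Suzuki–Miyaura coupling with a bulky electron-rich biarylphosphine should engage the hindered C6 bromide in the presence of the free phenols (extra base), and transmetalation and reductive elimination retain the E geometry of the alkenyl boronate.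

**Compound list**

1 | methyl (S)-2,2-dimethyl-1,3-dioxolane-4-carboxylate | COC(=O)[C@@H]1COC(C)(C)O1 | starting material
2 | (S)-2-(2,2-dimethyl-1,3-dioxolan-4-yl)propan-2-ol | CC(C)(O)[C@@H]1COC(C)(C)O1 | intermediate
3 | (S)-4-[2-(methoxymethoxy)propan-2-yl]-2,2-dimethyl-1,3-dioxolane | COCOC(C)(C)[C@@H]1COC(C)(C)O1 | intermediate
4 | (S)-3-(methoxymethoxy)-3-methylbutane-1,2-diol | COCOC(C)(C)[C@@H](O)CO | intermediate
5 | (S)-2-hydroxy-3-(methoxymethoxy)-3-methylbutyl 4-methylbenzenesulfonate (primary tosylate, not isolated) | COCOC(C)(C)[C@@H](O)COS(=O)(=O)c1ccc(C)cc1 | intermediate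
6 | (S)-2-[2-(methoxymethoxy)propan-2-yl]oxirane | COCOC(C)(C)[C@@H]1CO1 | intermediate
7 | lithium acetylide–ethylenediamine complex | [Li]C#C.NCCN | starting material
8 | (S)-2-(methoxymethoxy)-2-methylhex-5-yn-3-ol | COCOC(C)(C)[C@@H](O)CC#C | intermediate
9 | 4-bromo-3,5-dimethoxyphenol | COc1cc(O)cc(OC)c1Br | starting material
10 | 4-bromo-2-iodo-3,5-dimethoxyphenol | COc1cc(O)c(I)c(OC)c1Br | intermediate
11 | 2-bromo-4-iodo-1,3-dimethoxy-5-(methoxymethoxy)benzene | COCOc1cc(OC)c(Br)c(OC)c1I | intermediate
12 | (S)-6-[3-bromo-2,4-dimethoxy-6-(methoxymethoxy)phenyl]-2-(methoxymethoxy)-2-methylhex-5-yn-3-ol | COCOC(C)(C)[C@@H](O)CC#Cc1c(OCOC)cc(OC)c(Br)c1OC | intermediate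
13 | 4-(benzyloxy)-2-fluorobenzaldehyde | O=Cc1ccc(OCc2ccccc2)cc1F | starting material
14 | (S)-4-(benzyloxy)-2-({6-[3-bromo-2,4-dimethoxy-6-(methoxymethoxy)phenyl]-2-(methoxymethoxy)-2-methylhex-5-yn-3-yl}oxy)benzaldehyde | COCOC(C)(C)[C@@H](Oc1cc(OCc2ccccc2)ccc1C=O)CC#Cc1c(OCOC)cc(OC)c(Br)c1OC | intermediate
15 | oxetene from [2+2] addition of the formyl C=O to the alkyne (ring A on the oxygen-bearing alkene carbon, S at the ether carbon, new sp3 CH unassigned; not isolated) | COCOc1cc(OC)c(Br)c(OC)c1C1=C2C[C@@H](C(C)(C)OCOC)Oc3cc(OCc4ccccc4)ccc3C2O1 | intermediate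
16 | (S)-[8-(benzyloxy)-2-[2-(methoxymethoxy)propan-2-yl]-2,3-dihydro-1-benzoxepin-4-yl][3-bromo-2,4-dimethoxy-6-(methoxymethoxy)phenyl]methanone | COCOc1cc(OC)c(Br)c(OC)c1C(=O)C1=Cc2ccc(OCc3ccccc3)cc2O[C@H](C(C)(C)OCOC)C1 | intermediate
17 | (S)-[8-(benzyloxy)-2-(2-hydroxypropan-2-yl)-2,3-dihydro-1-benzoxepin-4-yl](3-bromo-6-hydroxy-2,4-dimethoxyphenyl)methanone | COc1cc(O)c(C(=O)C2=Cc3ccc(OCc4ccccc4)cc3O[C@H](C(C)(C)O)C2)c(OC)c1Br | intermediate
18 | (2''S)-4'-benzyloxy-6-bromo-5,7-dimethoxy-2,3-dihydro oxepinoflavone (chromanone, C2 and C3 unassigned; not isolated) | COc1cc2OC3C(C[C@@H](C(C)(C)O)Oc4cc(OCc5ccccc5)ccc34)C(=O)c2c(OC)c1Br | intermediate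
19 | 3-iodo derivative of chromanone 18 (not isolated) | COc1cc2OC3C(I)(C[C@@H](C(C)(C)O)Oc4cc(OCc5ccccc5)ccc34)C(=O)c2c(OC)c1Br | intermediate
20 | (2''S)-4'-benzyloxy-6-bromo-5,7-dimethoxy oxepinoflavone | COc1cc2oc3c(c(=O)c2c(OC)c1Br)C[C@@H](C(C)(C)O)Oc1cc(OCc4ccccc4)ccc1-3 | intermediate
21 | (2''S)-6-bromo-5,4'-dihydroxy-7-methoxy oxepinoflavone | COc1cc2oc3c(c(=O)c2c(O)c1Br)C[C@@H](C(C)(C)O)Oc1cc(O)ccc1-3 | intermediate
22 | (E)-4,4,5,5-tetramethyl-2-(3-methylbut-1-en-1-yl)-1,3,2-dioxaborolane | CC(C)/C=C/B1OC(C)(C)C(C)(C)O1 | starting material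
23 | (2''S)-5,4'-dihydroxy-7-methoxy-6-[(E)-3-methylbut-1-en-1-yl] oxepinoflavone (CNP0216454.2) | COc1cc2oc3c(c(=O)c2c(O)c1/C=C/C(C)C)C[C@@H](C(C)(C)O)Oc1cc(O)ccc1-3 | target

**Step count and risks**

Total steps: 14. Longest linear sequence: 12 steps (steps 1–5 and 8–14 from 1); the ring A branch (steps 6 and 7) joins at step 8.

Steps most likely to fail:

1. Step 12. The electrolysis may iodinate the activated C8 position of ring A or ring B, reduce the enone at the cathode, or stop at the chromanone stage. Fallback, from 17 back to 20: the two events are separated into known reactions. NaOAc in EtOH at reflux closes the phenol onto C2 by oxa-Michael addition to give chromanone 18, which is then isolated. DDQ in 1,4-dioxane at reflux dehydrogenates C2–C3 of 18 to give 20. No compound outside the list is made (F0).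

2. Step 13. While the mixture warms to cleave the 5-O-methyl group, the borate of the tertiary carbinol may ionise (chloride formation or elimination), or the secondary alkyl aryl ether of ring D may open. Fallback, from 20 back to 21: the tertiary alcohol is first silylated (TBSOTf, 2,6-lutidine, CH2Cl2, 0 °C) to the tert-butyldimethylsilyl ether F1. The BCl3/pentamethylbenzene cleavage is then run on this less basic oxygen pattern to give the bromodiphenol silyl ether F2. HF·pyridine in THF at rt removes silicon and gives 21.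

3. Step 9. Arylation by the hindered alkoxide may be slow, and it may lose to addition or hydride transfer to the aldehyde or to base-induced attack of the alkoxide on the aryl alkyne. Fallback, from 12 back to 14: the alkoxide of 12 (NaH, DMF) is arylated with 4-(benzyloxy)-2-fluorobenzonitrile, whose nitrile activates more strongly and offers no electrophilic carbonyl, to give the benzonitrile aryl ether F3. Reduction with i-Bu2AlH in toluene at −78 °C and aqueous acid work-up then gives the aldehyde 14.

**Further compounds**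

F0 | step 12 | none | none
F1 | step 13 | (2''S)-4'-benzyloxy-6-bromo-5,7-dimethoxy oxepinoflavone tert-butyldimethylsilyl ether (silyl on the tertiary oxygen) | COc1cc2oc3c(c(=O)c2c(OC)c1Br)C[C@@H](C(C)(C)O[Si](C)(C)C(C)(C)C)Oc1cc(OCc4ccccc4)ccc1-3
F2 | step 13 | (2''S)-6-bromo-5,4'-dihydroxy-7-methoxy oxepinoflavone tert-butyldimethylsilyl ether (silyl on the tertiary oxygen) | COc1cc2oc3c(c(=O)c2c(O)c1Br)C[C@@H](C(C)(C)O[Si](C)(C)C(C)(C)C)Oc1cc(O)ccc1-3
F3 | step 9 | (S)-4-(benzyloxy)-2-({6-[3-bromo-2,4-dimethoxy-6-(methoxymethoxy)phenyl]-2-(methoxymethoxy)-2-methylhex-5-yn-3-yl}oxy)benzonitrile | COCOC(C)(C)[C@@H](Oc1cc(OCc2ccccc2)ccc1C#N)CC#Cc1c(OCOC)cc(OC)c(Br)c1OC
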